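| flask | free monomer | initiator | remark | time |
|---|---|---|---|---|
| west | 3 M | 2.5 mol% | run made earlier |  |
| north-west | 3 M | 10 mol% | run made earlier |  |
| flask | 3.0 M | 5 mol% |  | 10 d |

| run | time / d | monomer in chains / % | free monomer / % |
|---|---|---|---|
| west | 1.04 | 3.1 | 98.5 |
| west | 2.08 | 6.3 | 93.6 |
| west | 3.00 | 11.1 | 89.1 |
| west | 4.00 | 14.3 | 86.0 |
| west | 5.00 | 18.7 | 80.4 |
| west | 6.00 | 23.2 | 76.2 |
| north-west | 0.417 | 2.8 | 97.9 |
| north-west | 1.25 | 12.0 | 88.2 |
| north-west | 2.00 | 21.4 | 79.1 |
| north-west | 3.00 | 33.0 | 65.1 |
| north-west | 5.00 | 55.2 | 45.5 |
| north-west | 6.00 | 62.8 | 36.5 |

(readings scatter by 0.5 percentage points)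

* whether the average number of monomer units in a chain (chains begun, living or dead) reaches 10 by 10 d (no / yes)
* average number of monomer units in a chain (chains begun, living or dead) at 10 d

- the average divides the monomer in chains by the number of chains begun, living and dead together
- the earlier runs do not show the number of chains; that part of a forecast is a guess

**Easy slope.** We start with a logarithm: with M the free monomer, ln M falls at 0.0525 /d in the west run and 0.186 /d in the north-west run, read from the second reading to the last. The flask's loading lies a factor of 2.00 from each, so we take their geometric mean, 0.0987 /d. Letting the first 1.04 d pass as start-up, our reckoning for the flask is 58.7% reacted at 10 d.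

**Counting turnovers.** For the flask this gives T = 11.7, where T is the reacted fraction of free monomer divided by the initiator loading, the monomer reacted per initiator charged (the usual theoretical degree of polymerisation). Our working rule is one initiator per chain begun, so the average chain is T divided by the share of initiator that began one, and T is its floor.

**Next run.** T stands above the wanted length of 10, and on our slope the floor passes that length at 8.06 d. So we keep 5 mol% and 10 d for the flask.

**The forecast.** The forecast answers yes and puts the length at 13, within 11 to 19, adding: “Lower efficiency raises it; transfer would lower it.” Our 11.7 stands below its 13, and we hold ours as a floor on our working rule, not as the length itself.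

**The result.** The flask answers yes, with 28.7 units in an average chain at 10 d.

    free monomer + initiator → living end + monomer in chains (k = 0.00478 /M/h)
    free monomer + living end → monomer in chains + living end, rate k2*[living end]*[free monomer] (k = 0.0679 /M/h)
    initiator → spent initiator (k = 0.0183 /h)

**Reading it.** At 10.0 d the flask holds 0.0629 M of living end and 0.0869 M of spent initiator, so the share of the initiator charged that began chains is 41.9%. T from the flask's own monomer in chains is 12.0, and divided by that share it gives 28.7. The north-west run, with a reading of 62.8% in chains at 6.00 d on 10 mol%, reads T = 6.28.

(The numbers in the tables stem from a simulated flask from invented constants, noise included.)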